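Retrosynthesis cuts first the seven O–benzyl bonds, then C4–H and the C4–C8 interflavan bond together (back to a flavan-4-one carbonyl and an 8-bromo-epicatechin ether), and last the C2–aryl bond of the upper unit (back to a chromone and an arylboronic acid).
Forward, no ring is built: the upper pyranone ring comes from 7-hydroxychromone and the lower flavan from (−)-epicatechin; the upper C2-aryl group is added first, the lower half is benzylated, brominated at C8 and benzylated at O3, the halves are joined in step 6, and hydrogenolysis ends the route.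
Enabling feature: C4 of the upper flavan is benzylic to ring A, para to the 7-oxygen and ortho-related to O1, so it can be a ketone and afterwards a strongly stabilised 4-aryl cation; C8 of the epicatechin ring A, between O1 and the 7-oxygen, is the innate site of electrophilic bromination.
Order at C4: the biosynthetic order (hydride, then aryl) is expected to put the incoming aryl axial and trans to the 2-aryl group; here the aryl goes on first and hydride last, so that axial hydride delivery leaves the two aryl groups cis (2S,4S).
Stereochemistry: C2 and C3 of the lower unit come from (−)-epicatechin, C2 of the upper unit from the chiral Pd ligand in step 2, and C4 of the upper unit from C2 by substrate control in step 6.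

Key step: step 6

Assumption: (R)-t-BuPyOx is taken to be the ligand enantiomer that gives the 2S flavanone (same facial sense as with cyclic enones); if the sense is the opposite one, (S)-t-BuPyOx is used instead.

Step 1
Reactants: 1 7-hydroxy-4H-chromen-4-one
Product: 2 7-(benzyloxy)-4H-chromen-4-one
Conditions: BnBr, K2CO3, DMF, rt
Reagents that add atoms: benzyl bromide BrCc1ccccc1
Why: Williamson etherification of the acidic 7-OH should give the benzyl ether, a group that survives organolithium and trifluoroacetic acid and leaves with the others in the last step.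

Step 2
Reactants: 2 7-(benzyloxy)-4H-chromen-4-one, 3 4-(benzyloxy)phenylboronic acid
Product: 4 (2S)-7-(benzyloxy)-2-[4-(benzyloxy)phenyl]-2,3-dihydro-4H-chromen-4-one
Conditions: Pd(OCOCF3)2 (5 mol %), (R)-t-BuPyOx (6 mol %), NH4PF6 (30 mol %), H2O (5 equiv), ClCH2CH2Cl, 60 °C
Reagents that add atoms: none
Why: Pd(II)/pyridine-oxazoline-catalysed asymmetric conjugate addition of an arylboronic acid to a chromone (Hayashi–Miyaura-type 1,4-addition) should set C2 as S through ligand control of the enone face in the aryl-palladium insertion, under neutral conditions that avoid retro-oxa-Michael racemisation of the flavanone.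

Step 3
Reactants: 5 (−)-epicatechin
Product: 6 5,7,3',4'-tetra-O-benzyl-(−)-epicatechin
Conditions: BnBr (4.2 equiv), K2CO3, DMF, 0 °C → rt, Ar
Reagents that add atoms: benzyl bromide BrCc1ccccc1
Why: Williamson etherification with carbonate base should alkylate the four phenolic OH groups and leave the secondary 3-OH and both stereocentres untouched, argon protecting the catechol from oxidation.

Step 4
Reactants: 6 5,7,3',4'-tetra-O-benzyl-(−)-epicatechin
Product: 7 8-bromo-5,7,3',4'-tetra-O-benzyl-(−)-epicatechin
Conditions: NBS (1.0 equiv), CH2Cl2, −78 °C → rt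
Reagents that add atoms: N-bromosuccinimide O=C1CCC(=O)N1Br
Why: Electrophilic aromatic bromination of the phloroglucinol-type ring A should take place at C8, between O1 and the 7-benzyloxy group, which is the established site selectivity for benzylated flavan-3-ols.

Step 5
Reactants: 7 8-bromo-5,7,3',4'-tetra-O-benzyl-(−)-epicatechin
Product: 8 8-bromo-3,5,7,3',4'-penta-O-benzyl-(−)-epicatechin
Conditions: NaH, BnBr, DMF, 0 °C → rt
Reagents that add atoms: benzyl bromide BrCc1ccccc1
Why: Williamson benzylation of the secondary alkoxide should remove the only acidic proton before the lithiation, with retention at C3 because the C–O bond is not broken.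

Step 6
Reactants: 8 8-bromo-3,5,7,3',4'-penta-O-benzyl-(−)-epicatechin, 4 (2S)-7-(benzyloxy)-2-[4-(benzyloxy)phenyl]-2,3-dihydro-4H-chromen-4-one
Product: 11 hepta-O-benzyl-cassiaflavan-(4α→8)-epicatechin, via aryllithium 9 (not isolated), via lithium carbinolate 10 (not isolated)
Conditions: t-BuLi (2.05 equiv), THF, −78 °C; then 4, THF, −78 → −40 °C; then Et3SiH (5 equiv), CF3CO2H (excess), CH2Cl2, −78 → 0 °C
Reagents that add atoms: none
Why: Bromine–lithium exchange gives the C8 aryllithium, which adds to the C4 carbonyl of the flavanone to give the tertiary lithium carbinolate; acidification ionises this doubly benzylic C4–O bond to the 4-aryl-flavan-4-yl cation, stabilised by the 7-benzyloxy group para and O1 ortho on ring A of the upper unit, and triethylsilane reduces it (ionic hydrogenation). The closest known reaction type is the addition of an 8-lithiated flavan-3-ol ether to a flavan-4-one followed by hydride/acid deoxygenation of the tertiary benzylic alcohol. No ring is closed. The one new stereocentre that persists, C4 of the upper unit, is controlled by C2: the pyran ring of the cation is a half-chair with the 2-aryl group equatorial, hydride enters C4 along the axial direction on the face of H-2 (chair-like transition state, trans to the 2-aryl group), and the epicatechin ring is left equatorial and cis to the 2-aryl group, i.e. 4S, while the configuration of the carbinolate carbon is without consequence because it is ionised. The step needs site selectivity for C8 over C6, secured by the bromine placed at C8 in step 4, and carbonyl addition in place of deprotonation at C3, favoured by the low temperature and the unhindered CH2 flank of the C4 carbonyl; an enolate that does form only returns 4 on acidification, so the C2 configuration of the product is not at risk. The silane is present before the acid so that the cation is reduced before it can lose a proton to the acid-sensitive flav-3-ene.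

Step 7
Reactants: 11 hepta-O-benzyl-cassiaflavan-(4α→8)-epicatechin
Product: 12 cassiaflavan-(4α→8)-epicatechin (target)
Conditions: H2 (1 atm), 20 % Pd(OH)2/C, THF/MeOH, rt
Reagents that add atoms: none
Why: Heterogeneous hydrogenolysis should cleave the seven benzyl ethers under conditions that leave the C2–O bonds and the C4–C8 bond of benzylated proanthocyanidins intact and touch no stereocentre.

Compound list
1 | 7-hydroxy-4H-chromen-4-one (7-hydroxychromone) | O=c1ccoc2cc(O)ccc12 | starting material
2 | 7-(benzyloxy)-4H-chromen-4-one | O=c1ccoc2cc(OCc3ccccc3)ccc12 | intermediate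
3 | 4-(benzyloxy)phenylboronic acid | OB(O)c1ccc(OCc2ccccc2)cc1 | starting material
4 | (2S)-7-(benzyloxy)-2-[4-(benzyloxy)phenyl]-2,3-dihydro-4H-chromen-4-one | O=C1C[C@@H](c2ccc(OCc3ccccc3)cc2)Oc2cc(OCc3ccccc3)ccc12 | intermediate
5 | (−)-epicatechin, (2R,3R)-2-(3,4-dihydroxyphenyl)chromane-3,5,7-triol | O[C@@H]1Cc2c(O)cc(O)cc2O[C@@H]1c1ccc(O)c(O)c1 | starting material
6 | 5,7,3',4'-tetra-O-benzyl-(−)-epicatechin, (2R,3R)-5,7-bis(benzyloxy)-2-[3,4-bis(benzyloxy)phenyl]chroman-3-ol | O[C@@H]1Cc2c(OCc3ccccc3)cc(OCc3ccccc3)cc2O[C@@H]1c1ccc(OCc2ccccc2)c(OCc2ccccc2)c1 | intermediate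
7 | 8-bromo-5,7,3',4'-tetra-O-benzyl-(−)-epicatechin, (2R,3R)-5,7-bis(benzyloxy)-2-[3,4-bis(benzyloxy)phenyl]-8-bromochroman-3-ol | O[C@@H]1Cc2c(OCc3ccccc3)cc(OCc3ccccc3)c(Br)c2O[C@@H]1c1ccc(OCc2ccccc2)c(OCc2ccccc2)c1 | intermediate
8 | 8-bromo-3,5,7,3',4'-penta-O-benzyl-(−)-epicatechin, (2R,3R)-3,5,7-tris(benzyloxy)-2-[3,4-bis(benzyloxy)phenyl]-8-bromochromane | O(Cc1ccccc1)[C@@H]1Cc2c(OCc3ccccc3)cc(OCc3ccccc3)c(Br)c2O[C@@H]1c1ccc(OCc2ccccc2)c(OCc2ccccc2)c1 | intermediate
9 | aryllithium, (2R,3R)-3,5,7-tris(benzyloxy)-2-[3,4-bis(benzyloxy)phenyl]chroman-8-yllithium (formed in the flask) | O(Cc1ccccc1)[C@@H]1Cc2c(OCc3ccccc3)cc(OCc3ccccc3)c([Li])c2O[C@@H]1c1ccc(OCc2ccccc2)c(OCc2ccccc2)c1 | intermediate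
10 | lithium carbinolate, lithium (2S)-7-(benzyloxy)-2-[4-(benzyloxy)phenyl]-4-[(2R,3R)-3,5,7-tris(benzyloxy)-2-[3,4-bis(benzyloxy)phenyl]chroman-8-yl]chroman-4-olate, C4 configuration not defined (formed in the flask) | O(Cc6ccccc6)c1ccc([C@@H]2CC(O[Li])(c3c(OCc6ccccc6)cc(OCc6ccccc6)c4c3O[C@H](c3ccc(OCc6ccccc6)c(OCc6ccccc6)c3)[C@H](OCc3ccccc3)C4)c3ccc(OCc4ccccc4)cc3O2)cc1 | intermediate
11 | hepta-O-benzyl-cassiaflavan-(4α→8)-epicatechin, (2R,3R)-3,5,7-tris(benzyloxy)-2-[3,4-bis(benzyloxy)phenyl]-8-[(2S,4S)-7-(benzyloxy)-2-[4-(benzyloxy)phenyl]chroman-4-yl]chromane | O(Cc6ccccc6)c1ccc([C@@H]2C[C@H](c3c(OCc6ccccc6)cc(OCc6ccccc6)c4c3O[C@H](c3ccc(OCc6ccccc6)c(OCc6ccccc6)c3)[C@H](OCc3ccccc3)C4)c3ccc(OCc4ccccc4)cc3O2)cc1 | intermediate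
12 | cassiaflavan-(4α→8)-epicatechin, (2R,3R)-2-(3,4-dihydroxyphenyl)-8-[(2S,4S)-7-hydroxy-2-(4-hydroxyphenyl)chroman-4-yl]chromane-3,5,7-triol | Oc1ccc([C@@H]2C[C@H](c3c(O)cc(O)c4c3O[C@H](c3ccc(O)c(O)c3)[C@H](O)C4)c3ccc(O)cc3O2)cc1 | target

Total step count: 7
Longest linear sequence: 5 steps (steps 3, 4, 5, 6 and 7, from 5)

Steps most likely to fail

Step 6. The hindered aryllithium may deprotonate the flavanone at C3 in place of adding to the carbonyl, and the hydride transfer may show incomplete facial selectivity or be overtaken by elimination to the flavene. The fallback sets out from 4 and 8 and comes back to the route at 12. Compound 4 is converted with Tf2O and 2,6-di-tert-butyl-4-methylpyridine in CH2Cl2 into the enol triflate (2S)-7-(benzyloxy)-2-[4-(benzyloxy)phenyl]-2H-chromen-4-yl trifluoromethanesulfonate F1. Miyaura borylation (B2pin2, PdCl2(dppf), KOAc, dioxane) turns it into the flav-3-en-4-yl boronate F2. Suzuki–Miyaura coupling of F2 with bromide 8 (Pd(OAc)2, SPhos, K3PO4, toluene/H2O) forms the same C4–C8 bond and gives the 4-aryl-flav-3-ene F3. Hydrogenation over Pd(OH)2/C should then add hydrogen to the C3=C4 bond from the face opposite the 2-aryl group, which again gives the 2,4-cis arrangement, and remove the seven benzyl groups in the same operation to give 12.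

Step 2. Insertion into the electron-rich 7-alkoxychromone may be slow, so that protodeboronation of the electron-rich boronic acid competes and the enantiomeric purity is eroded. The fallback sets out from 2 (with 3) and comes back at 4. Conjugate addition with an achiral catalyst (Pd(OCOCF3)2, 2,2'-bipyridine) gives the racemic flavanone F4. This is resolved by preparative chromatography on a polysaccharide chiral stationary phase, and the 2S enantiomer is taken on as 4.

Step 7. The hindered benzyl ethers next to the interflavan bond may be cleaved incompletely, benzylic C–O bonds may open on prolonged exposure, and the free catechol may oxidise during isolation. The fallback sets out from 11 and comes back at 12. The ethers are cleaved by Lewis acid in place of hydrogen (BCl3 with pentamethylbenzene as benzyl cation scavenger, CH2Cl2, −78 °C); this fallback makes no further compound (F0).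

Further compounds
F1 | step 6 | (2S)-7-(benzyloxy)-2-[4-(benzyloxy)phenyl]-2H-chromen-4-yl trifluoromethanesulfonate | O=S(=O)(OC1=C[C@@H](c2ccc(OCc3ccccc3)cc2)Oc2cc(OCc3ccccc3)ccc12)C(F)(F)F
F2 | step 6 | (2S)-7-(benzyloxy)-2-[4-(benzyloxy)phenyl]-4-(4,4,5,5-tetramethyl-1,3,2-dioxaborolan-2-yl)-2H-chromene | CC1(C)OB(OC1(C)C)C1=C[C@@H](c2ccc(OCc3ccccc3)cc2)Oc2cc(OCc3ccccc3)ccc12
F3 | step 6 | (2R,3R)-3,5,7-tris(benzyloxy)-2-[3,4-bis(benzyloxy)phenyl]-8-[(2S)-7-(benzyloxy)-2-[4-(benzyloxy)phenyl]-2H-chromen-4-yl]chromane | O(Cc6ccccc6)c1ccc([C@@H]2C=C(c3c(OCc6ccccc6)cc(OCc6ccccc6)c4c3O[C@H](c3ccc(OCc6ccccc6)c(OCc6ccccc6)c3)[C@H](OCc3ccccc3)C4)c3ccc(OCc4ccccc4)cc3O2)cc1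
F4 | step 2 | rac-7-(benzyloxy)-2-[4-(benzyloxy)phenyl]-2,3-dihydro-4H-chromen-4-one | O=C1CC(c2ccc(OCc3ccccc3)cc2)Oc2cc(OCc3ccccc3)ccc12
F0 | step 7 | none | none
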